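**Retrosynthetic overview**

1. Target ⇐ axial-selective mono-reduction of the hexacyclic 3,21-dione ⇐ oxidation of the hexacyclic 3,21-diol.
2. Seven-membered carbocycle and oxolane (C8–C27 and O–C14 bonds), formed together and last ⇐ acid-triggered opening of an 8β,26-spiro-epoxide by the C14=C27 methylene of a C11–C12-linked bis-decalin.
3. Epoxide and methylene ⇐ the two carbonyls of a C2-symmetric tetracyclic 8,14-diketone (one Wittig reaction, one sulfur-ylide epoxidation).
4. Rings A, B and D, E, formed together and first ⇐ two-directional epoxide-initiated cation–olefin tetracyclization of a bis(epoxide) bis(silyl enol ether) ⇐ oxidative C11–C12 dimerization of a siloxyallyl anion (acylsilane, vinyllithium, Brook rearrangement).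
5. All stereocentres ⇐ one organocatalytic Shi epoxidation of achiral geranyl acetate; the (S)-epoxide is used twice.

Convention and assumption: onocerane numbering is used (left decalin C1–C10 with methyls C23–C25, link C11–C12, right decalin C13–C22 with methyls C28–C30, C26 on C8, C27 on C14); α/β refer to each decalin in steroid orientation with its angular methyl β; the C21 hydroxyl of the target is read from the SMILES as axial (21R).

**Route**

Step 1
Reactants: 1 geranyl acetate
Product: 2 (S)-6,7-epoxygeranyl acetate
Conditions: L-fructose-derived Shi ketone (1,2:4,5-di-O-isopropylidene-β-L-erythro-2,3-hexodiulo-2,6-pyranose, 30 mol%), KHSO5 (as 2KHSO5·KHSO4·K2SO4, 1.4 equiv), K2CO3, n-Bu4NHSO4 (4 mol%), MeCN–CH2(OMe)2–aq. buffer pH 10.5, 0 °C, 2 h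
Reagents that add atoms: potassium peroxymonosulfate (KHSO5), [K+].[O-]S(=O)(=O)OO
Why: Shi asymmetric epoxidation, in which the chiral dioxirane made from the ketone and KHSO5 transfers oxygen through a spiro transition state to the electron-rich 6,7-alkene only (the 2,3-alkene is deactivated by the allylic acetate), the L-fructose-derived catalyst giving the (S)-epoxide (about 90% ee expected), the stereocentre that later controls every ring stereocentre.

Step 2
Reactants: 2 (S)-6,7-epoxygeranyl acetate
Product: 3 (S)-6,7-epoxygeraniol
Conditions: K2CO3 (0.2 equiv), MeOH, 0 °C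
Reagents that add atoms: none
Why: Base-catalysed transesterification (methanolysis) removes the acetate while the trisubstituted epoxide is inert to K2CO3 in MeOH at 0 °C.

Step 3
Reactants: 3 (S)-6,7-epoxygeraniol
Product: 5 (S)-6,7-epoxygeranyl bromide, via allylic mesylate 4 (not isolated)
Conditions: MsCl, Et3N, THF, −45 °C; then LiBr, THF, 0 °C
Reagents that add atoms: lithium bromide (LiBr), [Li+].[Br-]
Why: Mesylation followed by SN2 displacement with bromide gives the allylic bromide without touching the epoxide or the E alkene.

Step 4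
Reactants: 6 acetyltrimethylsilane; 7 cyclohexylamine
Product: 8 N-cyclohexyl-1-(trimethylsilyl)ethan-1-imine
Conditions: 4 Å molecular sieves, Et2O, 23 °C
Reagents that add atoms: none
Why: Imine condensation of the electrophilic acylsilane carbonyl with a primary amine gives the metalloenamine precursor that allows clean mono-alkylation.

Step 5
Reactants: 8 N-cyclohexyl-1-(trimethylsilyl)ethan-1-imine; 5 (S)-6,7-epoxygeranyl bromide
Product: 11 (4E,8S)-8,9-epoxy-5,9-dimethyl-1-(trimethylsilyl)dec-4-en-1-one, via lithium aza-enolate 9 (not isolated), via alkylated imine 10 (not isolated)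
Conditions: LiN(i-Pr)2, THF, −78 → 0 °C; then 5, −78 → −20 °C; then aq. AcOH–NaOAc (pH 4.5), pentane, 0 °C
Reagents that add atoms: water, O
Why: Stork metalloenamine alkylation, in which the lithiated imine displaces the primary allylic bromide by SN2 and buffered hydrolysis releases the acylsilane while the epoxide survives at pH 4.5.

Step 6
Reactants: 11 (4E,8S)-8,9-epoxy-5,9-dimethyl-1-(trimethylsilyl)dec-4-en-1-one (2 equiv); 12 tetravinylstannane Sn(CH=CH2)4 (0.5 equiv)
Product: 16 (3S,6E,10Z,14Z,18E,22S)-2,3:22,23-diepoxy-2,6,19,23-tetramethyl-10,15-bis(trimethylsilyloxy)tetracosa-6,10,14,18-tetraene, via vinyllithium 13 (not isolated), via lithium silylcarbinolate 14 (not isolated), via siloxyallyllithium 15 (not isolated)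
Conditions: 12, n-BuLi (2 equiv), Et2O, 0 °C; then 11, Et2O, −78 °C; THF, −78 → −40 °C; then I2 (0.5 equiv per 11), −78 °C
Reagents that add atoms: none
Why: Four-component coupling in which vinyllithium adds to the acylsilane, the 1,2-Brook rearrangement of the α-silyl alkoxide gives the (Z)-siloxyallyl anion, and oxidative dimerization with I2 joins two anions at their terminal carbons to make the C11–C12 bond, the pairing of two halves of about 90% ee leaving the C2-symmetric dimer nearly enantiopure.

Step 7
Reactants: 16 bis(epoxide) bis(silyl enol ether)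
Product: 17 (3S,21S)-3,21-dihydroxy-26,27-dinoronocerane-8,14-dione
Conditions: MeAlCl2 (3 equiv), CH2Cl2, −94 °C; then H2O
Reagents that add atoms: none
Why: Two-directional epoxide-initiated cation–olefin cyclization (Lewis-acid polyene cyclization), in which each (S)-epoxide opens with inversion at its tertiary carbon through chair–chair folding and the (Z)-silyl enol ethers terminate as the C8 and C14 ketones, so that the epoxide stereocentres fix C5, C10, C9 and their counterparts C17, C18, C13 (trans-decalins, equatorial C11–C12 link).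

Step 8
Reactants: 17 (3S,21S)-3,21-dihydroxy-26,27-dinoronocerane-8,14-dione
Product: 18 (3S,21S)-3,21-dihydroxy-26-noronocer-14(27)-en-8-one
Conditions: Ph3PCH3Br (1.1 equiv), KOt-Bu (1.1 equiv), toluene, 80 °C; recovered 17 recycled
Reagents that add atoms: methyltriphenylphosphonium bromide, C[P+](c1ccccc1)(c1ccccc1)c1ccccc1.[Br-]
Why: Wittig methylenation in which one equivalent of ylide reacts statistically with the two equivalent, mutually remote ketones, the C2 symmetry guaranteeing a single mono-olefin (about 45% per pass).

Step 9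
Reactants: 18 (3S,21S)-3,21-dihydroxy-26-noronocer-14(27)-en-8-one
Product: 19 (3S,21S)-8β,26-epoxyonocer-14(27)-ene-3,21-diol
Conditions: Me3SI (3 equiv), n-BuLi (3 equiv), THF, −10 °C; then 18, −10 → 23 °C
Reagents that add atoms: trimethylsulfonium iodide, C[S+](C)C.[I-]
Why: Corey–Chaykovsky epoxidation in which the sulfur ylide adds to the C8 carbonyl from the α face (equatorial attack, the β face being shielded by the axial C10 methyl), so that ring closure places C26 equatorial and the epoxide oxygen axial (8β).

Step 10
Reactants: 19 (3S,21S)-8β,26-epoxyonocer-14(27)-ene-3,21-diol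
Product: 20 (3S,21S)-14,26-epoxy-8,27-cycloonocerane-3,21-diol
Conditions: Ph4PBF4 (20 mol%), (CF3)2CHOH, 0 °C, 2 mM
Reagents that add atoms: none
Why: Proposed new method: hydrogen-bond activation of the axial spiro-epoxide by the fluorinated alcohol ionizes C8–O while the C14=C27 methylene, held five atoms away by the C11–C12 link, attacks C8 through C27 on the α face anti to the departing oxygen (the β face is blocked by the axial C10 methyl), closing the seven-membered ring and setting C8, after which the tertiary C14 cation is captured by the C26 oxygen to close the oxolane, the bicyclo[4.2.1] geometry allowing only the required C14 configuration; the closest known reaction types are epoxide-initiated cation–olefin cyclization (invertive opening at the tertiary epoxide carbon) and acid-promoted (3+2) annulation or Prins cyclization of epoxides with alkenes, not yet shown for a seven-membered closure between two preformed decalins.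

Step 11
Reactants: 20 (3S,21S)-14,26-epoxy-8,27-cycloonocerane-3,21-diol
Product: 21 14,26-epoxy-8,27-cycloonocerane-3,21-dione
Conditions: Dess–Martin periodinane (2.5 equiv), CH2Cl2, 23 °C
Reagents that add atoms: none
Why: Dess–Martin oxidation converts both equatorial secondary alcohols into ketones and leaves the ether and all ring stereocentres untouched.

Step 12
Reactants: 21 14,26-epoxy-8,27-cycloonocerane-3,21-dione
Product: 22 (21R)-21-hydroxy-14,26-epoxy-8,27-cycloonoceran-3-one
Conditions: LiBH(s-Bu)3 (1.0 equiv), THF, −78 °C; then H2O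
Reagents that add atoms: none
Why: Ketone reduction by a bulky trialkylborohydride, in which hydride enters the 4,4-dimethyl-3-ketone of ring E from the equatorial side and sets the axial (21R) alcohol, but because the two carbonyls have the same local surroundings the reaction is run to half conversion and gives 22 together with its C3-reduced regioisomer, the diol and unreacted 21 (about one quarter 22 per pass), all of which are separated and returned through step 11.

**Compound list**

1 | geranyl acetate, (2E)-3,7-dimethylocta-2,6-dien-1-yl acetate | CC(=O)OC/C=C(C)/CCC=C(C)C | starting material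
2 | (S)-6,7-epoxygeranyl acetate, (2E,6S)-6,7-epoxy-3,7-dimethyloct-2-en-1-yl acetate | CC(=O)OC/C=C(C)/CC[C@@H]1OC1(C)C | intermediate
3 | (S)-6,7-epoxygeraniol | OC/C=C(C)/CC[C@@H]1OC1(C)C | intermediate
4 | (S)-6,7-epoxygeranyl methanesulfonate | CS(=O)(=O)OC/C=C(C)/CC[C@@H]1OC1(C)C | intermediate
5 | (S)-6,7-epoxygeranyl bromide | BrC/C=C(C)/CC[C@@H]1OC1(C)C | intermediate
6 | acetyltrimethylsilane | CC(=O)[Si](C)(C)C | starting material
7 | cyclohexylamine | NC1CCCCC1 | starting material
8 | N-cyclohexyl-1-(trimethylsilyl)ethan-1-imine | CC(=NC1CCCCC1)[Si](C)(C)C | intermediate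
9 | lithium N-cyclohexyl-N-[1-(trimethylsilyl)vinyl]amide (lithium aza-enolate of 8) | [Li]N(C1CCCCC1)C(=C)[Si](C)(C)C | intermediate
10 | (4E,8S)-N-cyclohexyl-8,9-epoxy-5,9-dimethyl-1-(trimethylsilyl)dec-4-en-1-imine | C[Si](C)(C)C(=NC1CCCCC1)CC/C=C(C)/CC[C@@H]2OC2(C)C | intermediate
11 | (4E,8S)-8,9-epoxy-5,9-dimethyl-1-(trimethylsilyl)dec-4-en-1-one | C[Si](C)(C)C(=O)CC/C=C(C)/CC[C@@H]1OC1(C)C | intermediate
12 | tetravinylstannane, Sn(CH=CH2)4 | C=C[Sn](C=C)(C=C)C=C | starting material
13 | vinyllithium | [Li]C=C | intermediate
14 | lithium (6E,10S)-10,11-epoxy-7,11-dimethyl-3-(trimethylsilyl)dodeca-1,6-dien-3-olate (both C3 epimers) | [Li]OC(C=C)([Si](C)(C)C)CC/C=C(C)/CC[C@@H]1OC1(C)C | intermediate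
15 | (2Z,6E,10S)-10,11-epoxy-7,11-dimethyl-3-(trimethylsilyloxy)dodeca-2,6-dien-1-yllithium | [Li]C/C=C(O[Si](C)(C)C)/CC/C=C(C)/CC[C@@H]1OC1(C)C | intermediate
16 | (3S,6E,10Z,14Z,18E,22S)-2,3:22,23-diepoxy-2,6,19,23-tetramethyl-10,15-bis(trimethylsilyloxy)tetracosa-6,10,14,18-tetraene | CC1(C)O[C@H]1CC/C(C)=C/CC/C(O[Si](C)(C)C)=C/CC/C=C(O[Si](C)(C)C)/CC/C=C(C)/CC[C@@H]1OC1(C)C | intermediate
17 | (3S,21S)-3,21-dihydroxy-26,27-dinoronocerane-8,14-dione; C2-symmetric, both decalins trans-fused (H-5, H-17 α; C25, C28 methyls β), H-9 and H-13 axial with the C11–C12 link equatorial, both hydroxyls equatorial | CC1(C)[C@@H](O)CC[C@@]2(C)[C@H]1CCC(=O)[C@@H]2CC[C@H]3C(=O)CC[C@H]4C(C)(C)[C@@H](O)CC[C@]34C | intermediate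
18 | (3S,21S)-3,21-dihydroxy-26-noronocer-14(27)-en-8-one (C8 ketone in the left decalin, C14 exocyclic methylene in the right) | CC1(C)[C@@H](O)CC[C@@]2(C)[C@H]1CCC(=O)[C@@H]2CC[C@H]3C(=C)CC[C@H]4C(C)(C)[C@@H](O)CC[C@]34C | intermediate
19 | (3S,21S)-8β,26-epoxyonocer-14(27)-ene-3,21-diol (epoxide oxygen axial on the β face of C8, C26 equatorial) | CC1(C)[C@@H](O)CC[C@@]2(C)[C@H]1CC[C@@]5(CO5)[C@@H]2CC[C@H]3C(=C)CC[C@H]4C(C)(C)[C@@H](O)CC[C@]34C | intermediate
20 | (3S,21S)-14,26-epoxy-8,27-cycloonocerane-3,21-diol (C27 links C8 and C14, oxygen links C26 and C14; on C8: C26 axial β, C27 equatorial α; on C14: C27 axial, oxygen equatorial; both hydroxyls equatorial) | CC1(C)[C@@H](O)CC[C@@]2(C)[C@H]1CC[C@]13CO[C@@]4(CC[C@H]5C(C)(C)[C@@H](O)CC[C@]5(C)[C@H]4CC[C@@H]12)C3 | intermediate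
21 | 14,26-epoxy-8,27-cycloonocerane-3,21-dione | CC1(C)C(=O)CC[C@@]2(C)[C@H]1CC[C@]13CO[C@@]4(CC[C@H]5C(C)(C)C(=O)CC[C@]5(C)[C@H]4CC[C@@H]12)C3 | intermediate
22 | (21R)-21-hydroxy-14,26-epoxy-8,27-cycloonoceran-3-one, CNP0211850.1 (C21 hydroxyl axial, cis to H-17) | CC1(C)C(=O)CC[C@@]2(C)[C@H]1CC[C@]13CO[C@@]4(CC[C@H]5C(C)(C)[C@H](O)CC[C@]5(C)[C@H]4CC[C@@H]12)C3 | target

**Step count and risks**

Total step count: 12. Longest linear sequence: 11 steps (1, 2, 3, 5, 6, 7, 8, 9, 10, 11, 12).

Step 8 (statistical mono-methylenation). The yield is capped near 50% per pass and 18 must be separated from 17 and from the bis-olefin. The fallback sets out from 17 and comes back at 20. Both ketones are methylenated with excess Ph3P=CH2 (toluene, 80 °C) to give (+)-α-onocerin F1. One methylene is then epoxidized with m-CPBA (1 equiv, NaHCO3, CH2Cl2, 0 °C), the peracid attacking the open α face, to give 8α,26-epoxyonocer-14(27)-ene-3,21-diol F2, the C8 epimer of the epoxide in 19. Under the step 10 conditions F2 ionizes to the same C8 cation as 19 and closes to 20. The desymmetrizing event is thus moved from the olefination to the epoxidation, and the bis-olefin by-product of step 8 can be fed into this branch.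

Step 10 (the proposed new step). The C8 cation may undergo hydride shift to the C26 aldehyde, or eliminate to an allylic alcohol, before the seven-membered closure takes place. The fallback uses known chemistry, sets out from 19 and comes back at 20. Titanocene monochloride Cp2TiCl (trivalent titanium, made from Cp2TiCl2 and Mn powder, THF, 23 °C) opens the epoxide homolytically to the tertiary C8 radical. This radical adds in 7-endo fashion to the C14=C27 methylene, a documented way to seven-membered carbocycles. The tertiary C14 radical is trapped by a second Cp2TiCl and loses Cp2Ti(H)Cl to give (3S,21S)-8,27-cycloonocer-14-ene-3,21,26-triol F3, together with its 13(14)-ene isomer. Camphorsulfonic acid in CH2Cl2 then protonates either alkene isomer to the C14 cation, which the C26 hydroxyl captures (Markovnikov hydroalkoxylation) to give 20.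

Step 12 (end-differentiating reduction). No small hydride can tell the C21 carbonyl from the C3 carbonyl, so the step gives at best about a quarter of the material as 22 per pass and depends on separating 22 from its regioisomer. The fallback sets out from 21 and comes back at 22. It changes from reagent control to binding-pocket control: 21 is screened against NADPH-dependent ketoreductases of the 3α-hydroxysteroid dehydrogenase type (i-PrOH recycling, buffer–DMSO, 30 °C). An enzyme binds the whole unsymmetrical core and can therefore select the ring E carbonyl and deliver the axial alcohol. This fallback makes no new compound, F0.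

Further compounds
F1 | step 8 | (+)-α-onocerin, onocera-8(26),14(27)-diene-3,21-diol with both hydroxyls equatorial (3S,21S) | CC1(C)[C@@H](O)CC[C@@]2(C)[C@H]1CCC(=C)[C@@H]2CC[C@H]3C(=C)CC[C@H]4C(C)(C)[C@@H](O)CC[C@]34C
F2 | step 8 | (3S,21S)-8α,26-epoxyonocer-14(27)-ene-3,21-diol (epoxide oxygen equatorial on the α face of C8) | CC1(C)[C@@H](O)CC[C@@]2(C)[C@H]1CC[C@]5(CO5)[C@@H]2CC[C@H]3C(=C)CC[C@H]4C(C)(C)[C@@H](O)CC[C@]34C
F3 | step 10 | (3S,21S)-8,27-cycloonocer-14-ene-3,21,26-triol (C26 hydroxymethyl axial β and C27 equatorial α on C8) | CC1(C)[C@@H](O)CC[C@@]2(C)[C@H]1CC[C@@]1(CO)CC3=CC[C@H]4C(C)(C)[C@@H](O)CC[C@]4(C)[C@H]3CC[C@@H]12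
F0 | step 12 | none | none
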